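Late in the delta run, between 14 min and 17 min, product grows by 0.0317 M/min, a sag I expect while c(substrate) and c(reagent) fall.

| flask | substrate | reagent | catalyst | time |
|---|---|---|---|---|
| epsilon | 1.00 M | 1.20 M | 0.0500 M |  |
| alpha | 0.400 M | 0.600 M | 0.0500 M |  |
| eta | 1.00 M | 0.600 M | 0.0500 M |  |
| delta | 3.00 M | 1.20 M | 0.0500 M |  |
| gamma | 1.00 M | 1.20 M | 0.0500 M | 51 min |

- epsilon run (time / min: [product] / M): 0.61: 0.007; 1.8: 0.046; 3.5: 0.098; 5.6: 0.206; 8.0: 0.352; 11: 0.468; 14: 0.579; 17: 0.671
- alpha run (time / min: [product] / M): 0.61: 0.003; 1.8: 0.019; 3.5: 0.046; 5.6: 0.088; 8.0: 0.144; 11: 0.191; 14: 0.237; 17: 0.274
- eta run (time / min: [product] / M): 0.61: 0.006; 1.8: 0.030; 3.5: 0.089; 5.6: 0.170; 8.0: 0.269; 11: 0.376; 14: 0.464; 17: 0.512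
- delta run (time / min: [product] / M): 0.61: 0.014; 1.8: 0.080; 3.5: 0.232; 5.6: 0.443; 8.0: 0.677; 11: 0.914; 14: 1.051; 17: 1.146

(standard deviation of a reading: 0.008 M)

- Overall: substrate + reagent -> product, with catalyst as catalyst.
- Constant volume, constant temperature.
- A reading of a species includes what of it is bound.
- "The second partner" is reagent.
- An order is taken over about fifteen percent of the charge, up and down.

1. apparent order in [reagent] of the starting rate, round the charge of the epsilon run (the rate where two percent of its substrate have turned into product)
2. apparent order in [substrate] of the starting rate, round the charge of the epsilon run (the rate where two percent of its substrate have turned into product) (one fixed amount of product, the same in the runs compared)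
3. the alpha run starts with 0.600 M less of substrate and of reagent than the epsilon run, and with no product. Compared where both hold the same amount of substrate, once fifteen percent of what the alpha run was charged with has turned into product, is the alpha run faster, slower or alike (within a tenth)?
4. product in the gamma run at 51 min, as a share of the substrate charged
5. which of these the readings show (an uncatalysed path runs beside / the product kills the catalyst / the catalyst wakes slowly / nothing beyond the main steps / the second partner is lost by itself / the product binds the second partner)

1. The early end is the strange one. In the delta run, product grows by 0.0555 M/min between 0.61 min and 1.8 min, but by 0.100 M/min between 3.5 min and 5.6 min, which is faster with less substrate and reagent present. So I take it that c(active catalyst) is rising: the catalyst wakes (an induction period). This is the concentration I follow.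

2. Upper bound. I assume the wake runs alike in all flasks, so two runs compared at one time hold the same c(active catalyst), and their product ratio is a rate ratio. At 3.5 min, delta over epsilon gives a reading of 0.784 for the order in substrate, which I call the true order. At a fixed amount of product, the faster run arrives earlier, with less active catalyst, so the apparent order lies below this.

3. Lower bound. Suppose c(active catalyst) grows in proportion to time. Then the rate grows with time and product with its square. At fixed product, the arrival time goes as one over the root of the full rate, and the rate as that root. The order then falls to 0.392, half of the true order.

4. Tightening. The square law, with 0.100 M/min as the full rate and the delta reading at 1.8 min, gives a wake time of 2.03 min. The epsilon run reaches 0.0200 M of product at about 1.19 min. The next term of the series adds that time over the wake time, divided by 6, to 0.5, which gives 0.597. This is the keep share, the part of a true order that survives comparison at fixed product. For the apparent order in substrate I commit to 0.468.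

5. The forecast gives 0.43 for substrate (from 0.28 to 0.62), inside my bracket but below my figure. It gives 0.15 for reagent, slower for the alpha run, 97.5% for the gamma run, and "the catalyst wakes slowly". Its grounds: “A faster run reaches that point earlier and with less active catalyst, so the orders shrink by about 0.6, to roughly 0.43 and 0.15.”

6. The simulation gives 0.47 for substrate, inside the bracket, 0.13 for reagent, slower for the alpha run, 98.4% for the gamma run, and "the catalyst wakes slowly".

    active catalyst + substrate → catalyst-substrate complex (1.950 /M/min)
    catalyst-substrate complex + reagent → product + active catalyst (6.300 /M/min)
    catalyst → active catalyst (0.3780 /min)

The order in substrate is 0.47 because the catalyst wakes slowly: the same flask with that slowness taken away gives 0.76, so a share of 0.618 survives, beside my keep share of 0.597. Carried to the order in catalyst, the keep share turns the 0.91 of the flask without the slow wake into 0.543, and the simulated order with the slow wake is 0.57.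

(The runs are simulated with made-up constants, and the scatter is random.)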